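Amounts first: of the substrate charged in beta, 14.5% stood unreacted at 1.67 d, and the argument below grows from that remainder.

| flask | substrate | reagent | temperature | remark | time |
|---|---|---|---|---|---|
| beta | 0.015 M | 0.0105 M | −20 °C | run made earlier |  |
| theta | 0.0075 M | 0.0105 M | −20 °C | run made earlier |  |
| ochre | 0.015 M | 0.0105 M (fed, over 15 d) | −20 °C | all else is in the flask from the start; the feed brings no volume worth counting | 20 d |
| red | 0.015 M (fed, over 40 h) | 0.0105 M | −20 °C | all else is in the flask from the start; the feed brings no volume worth counting | 20 d |
| amber | 0.015 M (fed, over 15 d) | 0.0105 M |  | the addition at −40 °C, then warmed to −20 °C; the feed brings no volume worth counting | 20 d |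
| blue | 0.015 M | 0.0105 M (in portions, 2, over 15 d) | −20 °C | first portion at the start, last at 15 d | 20 d |
| violet | 0.015 M (fed, over 15 d) | 0.0105 M | −20 °C | all else is in the flask from the start; the feed brings no volume worth counting | 20 d |

beta run (percent of the substrate charged)

| time / d | homo dimer / % | product / % |
|---|---|---|
| 1.67 | 65.5 | 20.0 |
| 2.50 | 68.3 | 21.9 |
| 4.00 | 70.8 | 23.4 |
| 8.00 | 72.9 | 24.4 |
| 12.0 | 72.8 | 25.1 |
| 20.0 | 73.3 | 26.4 |

theta run (percent of the substrate charged)

| time / h | homo dimer / % | product / % |
|---|---|---|
| 3.00 | 13.4 | 4.8 |
| 10.0 | 30.2 | 11.0 |
| 15.0 | 38.0 | 13.9 |
| 25.0 | 46.2 | 18.4 |
| 40.0 | 53.8 | 22.3 |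
| 50.0 | 56.3 | 23.4 |

(readings scatter by 0.3 percentage points)

- in percentages every species weighs as the substrate in it: one homo dimer counts as two
- the numbers in the tables scatter with a standard deviation of 0.3 percentage points
- the earlier runs do not show what temperature does; that part of a forecast is a guess

- the flask with the highest amount of homo dimer, in percent of the substrate charged ("all alike" if they lie within 1.5 percentage points) (ochre / red / amber / blue / violet / all alike)
- final homo dimer, as a percentage of the substrate charged, in ochre
- final homo dimer, as a percentage of the substrate charged, in red
- final homo dimer, as a percentage of the substrate charged, in amber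
- final homo dimer, as a percentage of the substrate charged, in blue
- final homo dimer, as a percentage of the substrate charged, in violet

Read as a second-order loss over both routes, that remainder gives a first half-life of 6.80 h at the beta charge. The theta remainder at 50.0 h gives 12.7 h, twice as long, at 0.0075 M against 0.015 M. The slow feed of 15 d holds 53.0 such half-lives: this number of half-lives per feed time is the turnover count.

The forecaster and I read that count differently. The forecast holds that the product share stays roughly fixed: "Delaying reagent (ochre, blue) therefore barely changes the dimer". It gives ochre 74.8%, red 71.5%, amber 70%, blue 74.2% and violet 65%, with ochre highest.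

I read the product share, the selectivity, as 26.4% in theta at 3.00 h against 23.4% in beta at 1.67 d, and theta has more reagent per substrate. Those shares, taken at different conversions, give no order, so as a crude working assumption I let product form at a rate proportional to substrate and reagent, with reagent taken as its charge. Product then follows a constant times the logarithm of one over the remainder, and in beta that logarithm stands at 1.93 where 20.0% of product was read. Scaled so, the assumption gives 29.5% at 4.00 d in beta against the reading of 23.4%, so it runs too high there and I hold it as a rough estimate. In ochre, reagent rises evenly through the feed, and with so large a count the same logarithm, weighted by reagent, comes to about one, because the half-life is far shorter than the feed. My estimate for ochre is therefore 10.4% product and about 89.6% homo dimer, higher than the top of the forecast's range.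

The flasks gave homo dimer of 91.2% in ochre, 70.2% in red, 72.7% in amber, 79.9% in blue and 61.3% in violet.

    substrate + reagent → product, rate k1*[substrate]^1.5*[reagent]^0.5 (k = 0.0321 /M/min, Ea = 62.0 kJ/mol)
    2 substrate → homo dimer (k = 0.0580 /M/min, Ea = 51.0 kJ/mol)
    (constants at −20 °C)

Ochre stands highest, 16 percentage points above the forecast, with 7.84% product at 20.0 d. The forecaster's view has its region in red, where reagent stood from the start and the count for the 40 h feed is 5.88, smaller than the slow feed's: red gave 70.2% against the forecast's 71.5%.

In the neighbour flask, violet's recipe with 0.0060 M of substrate, the count falls with the charge to 21.2. Feed balanced against second-order loss holds substrate at one over the root of the count, and the 5.00 d after the feed add the count times 0.333 to the reciprocal, giving 8.57% left. The computed flask left 6.60% substrate, with 51.1% homo dimer.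

(All runs were generated by integration for an exercise, and the scatter is random.)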